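**Plan**

- Retrosynthesis: remove the 21 benzyl ethers; cut the upper interflavan bond C-4(upper)–C-8(central); then cut, in one operation, the central pyran ring at C-2–C-3 together with the lower interflavan bond C-4(central)–C-8(lower).
- Enabling feature: in the central unit C-2 is an acetal-level carbon (bound to ring oxygen O-1 and ring B), C-3 carries the galloyloxy group, and C-4 is benzylic to the 1,3,5-trioxygenated ring A. An O-1 oxocarbenium at C-2 can therefore be attacked by C-3 of a ring-A styrenyl gallate, and the C-4 cation left behind is stabilised by ring A.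
- Forward: the upper and lower units come from (−)-epicatechin (benzylation, galloylation, C-4 oxidation). The central unit is assembled from 2,4,6-trihydroxybenzaldehyde (ring A), 3,4-bis(benzyloxy)benzaldehyde (C-2 and ring B) and tribenzylgallic acid, carried as a (Z)-enol ester.
- Order: the central pyran ring is the last ring formed and is closed onto the lower unit (step 12); the upper unit is joined next, then all benzyl groups are removed.
- Stereochemistry: outer units from the chiral pool; central C-2/C-3 cis from the Z enol ester, absolute sense from a chiral Brønsted acid counter-anion, C-4 trans to O-3 by galloyl participation; upper C-4 trans by the same participation.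

Key step: step 12

Catalyst choice: the acid of step 12 is taken as whichever antipode delivers the (2R,3R) ring.

**Route**

Step 1
Reactants: 1 (−)-epicatechin
Product: 2 5,7,3′,4′-tetra-O-benzyl-(−)-epicatechin
Conditions: BnBr (4.4 equiv), K2CO3, DMF, 0 °C → rt
Reagents that add atoms: benzyl bromide, BrCc1ccccc1
Why: Williamson etherification of the four phenols, which are far more acidic than the C-3 alcohol, so the secondary hydroxyl stays free and no stereocenter is touched.

Step 2
Reactants: 2 5,7,3′,4′-tetra-O-benzyl-(−)-epicatechin; 3 3,4,5-tris(benzyloxy)benzoic acid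
Product: 4 5,7,3′,4′-tetra-O-benzyl-(−)-epicatechin 3-O-[3,4,5-tris(benzyloxy)benzoate] (lower unit, nucleophile)
Conditions: DCC, DMAP (cat.), CH2Cl2, rt
Reagents that add atoms: none
Why: Steglich esterification of the axial C-3 hydroxyl, with retention at C-3 because its C–O bond is not broken.

Step 3
Reactants: 2 5,7,3′,4′-tetra-O-benzyl-(−)-epicatechin
Product: 5 4β-(2-ethoxyethoxy)-5,7,3′,4′-tetra-O-benzyl-(−)-epicatechin (2,3-cis, 3,4-trans)
Conditions: DDQ (2 equiv), 2-ethoxyethanol (5 equiv), CH2Cl2, rt
Reagents that add atoms: 2-ethoxyethanol, CCOCCO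
Why: DDQ benzylic oxidation at C-4 (activated by the ring-A oxygens) with capture by the alcohol anti to the axial C-3 substituent, which sets the 3,4-trans (4β) centre.

Step 4
Reactants: 5 4β-(2-ethoxyethoxy)-5,7,3′,4′-tetra-O-benzyl-(−)-epicatechin; 3 3,4,5-tris(benzyloxy)benzoic acid
Product: 6 4β-(2-ethoxyethoxy)-5,7,3′,4′-tetra-O-benzyl-(−)-epicatechin 3-O-[3,4,5-tris(benzyloxy)benzoate] (upper unit, electrophile)
Conditions: DCC, DMAP (cat.), CH2Cl2, rt
Reagents that add atoms: none
Why: Steglich esterification of the C-3 hydroxyl under neutral conditions that leave the acid-labile C-4 ether and all stereocenters untouched.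

Step 5
Reactants: 7 2,4,6-trihydroxybenzaldehyde
Product: 8 4,6-bis(benzyloxy)-2-hydroxybenzaldehyde
Conditions: BnBr (2.05 equiv), K2CO3 (2.1 equiv), DMF, rt
Reagents that add atoms: benzyl bromide, BrCc1ccccc1
Why: Williamson etherification that stops at the dibenzyl ether because the last ortho hydroxyl is chelated to the aldehyde and is the least nucleophilic.

Step 6
Reactants: 8 4,6-bis(benzyloxy)-2-hydroxybenzaldehyde
Product: 9 4,6-bis(benzyloxy)-2-(triisopropylsilyloxy)benzaldehyde
Conditions: TIPSCl, imidazole, DMF, 40 °C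
Reagents that add atoms: triisopropylsilyl chloride, CC(C)[Si](Cl)(C(C)C)C(C)C
Why: Silyl ether formation masks the phenol that would otherwise add to the alkyne made in the next steps.

Step 7
Reactants: 9 4,6-bis(benzyloxy)-2-(triisopropylsilyloxy)benzaldehyde
Product: 10 [3,5-bis(benzyloxy)-2-ethynylphenoxy]triisopropylsilane
Conditions: TMSCHN2, LDA, THF, −78 °C → rt
Reagents that add atoms: (trimethylsilyl)diazomethane, C[Si](C)(C)C=[N+]=[N-]
Why: Colvin rearrangement (addition of lithiated trimethylsilyldiazomethane, Peterson-type elimination, loss of N2 and 1,2-shift in one flask) gives the terminal alkyne under aprotic conditions that spare the aryl silyl ether.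

Step 8
Reactants: 10 [3,5-bis(benzyloxy)-2-ethynylphenoxy]triisopropylsilane; 3 3,4,5-tris(benzyloxy)benzoic acid
Product: 11 (Z)-2-[2,4-bis(benzyloxy)-6-(triisopropylsilyloxy)phenyl]ethenyl 3,4,5-tris(benzyloxy)benzoate
Conditions: Ru(2-methylallyl)2(Ph2P(CH2)4PPh2) (3 mol %), toluene, 60 °C
Reagents that add atoms: none
Why: Ru-catalysed anti-Markovnikov addition of a carboxylic acid to a terminal arylalkyne, which with this bis(allyl) diphosphine catalyst class places the carboxylate on the terminal carbon and gives the Z enol ester.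

Step 9
Reactants: 11 (Z)-2-[2,4-bis(benzyloxy)-6-(triisopropylsilyloxy)phenyl]ethenyl 3,4,5-tris(benzyloxy)benzoate
Product: 12 (Z)-2-[2,4-bis(benzyloxy)-6-hydroxyphenyl]ethenyl 3,4,5-tris(benzyloxy)benzoate
Conditions: TBAF, AcOH, THF, 0 °C
Reagents that add atoms: none
Why: Fluoride cleavage of the aryl silyl ether, buffered with acetic acid so that no free phenoxide attacks the enol ester; the alkene geometry is kept.

Step 10
Reactants: 13 3,4-bis(benzyloxy)benzaldehyde
Product: 14 3,4-bis(benzyloxy)benzaldehyde dimethyl acetal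
Conditions: HC(OMe)3, PPTS (cat.), MeOH, rt; then Et3N
Reagents that add atoms: trimethyl orthoformate, COC(OC)OC
Why: Acid-catalysed acetalisation driven to completion by the orthoformate as water scavenger.

Step 11
Reactants: 14 3,4-bis(benzyloxy)benzaldehyde dimethyl acetal; 12 (Z)-2-[2,4-bis(benzyloxy)-6-hydroxyphenyl]ethenyl 3,4,5-tris(benzyloxy)benzoate
Product: 16 mixed O-aryl O-methyl acetal of 3,4-bis(benzyloxy)benzaldehyde on the phenol oxygen of 12, via α-chloro ether 15 (not isolated)
Conditions: 14, AcCl (1.05 equiv), CH2Cl2, 0 °C; then 12, iPr2NEt, CH2Cl2, −40 → 0 °C; Et3N-deactivated silica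
Reagents that add atoms: none
Why: Acetal-to-α-chloro-ether exchange with acetyl chloride followed by O-alkylation of the phenol under amine base (the reaction type of alkoxymethyl ether formation) installs the O-1–C-2 bond at the aldehyde oxidation level; the acetal carbon is racemic and is planarised again in step 12.

Step 12
Reactants: 16 mixed O-aryl O-methyl acetal; 4 lower unit (3 equiv, excess recovered)
Product: 19 benzyl-protected epicatechin gallate-(4β→8)-epicatechin gallate dimer (tetradeca-O-benzyl procyanidin B2 3,3′-di-O-gallate), via O-aryl oxocarbenium ion 17 (not isolated), via cis-fused dioxolan-2-ylium ion 18 (not isolated)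
Conditions: 3,3′-bis(2,4,6-triisopropylphenyl)-1,1′-binaphthyl-2,2′-diyl N-triflylphosphoramide (10 mol %, the enantiomer that leads to 19), 5 Å MS, CH2Cl2 (0.01 M), −60 → −20 °C
Reagents that add atoms: none
Why: Proposed new method: acid ionisation of mixed acetal 16 with loss of methanol (taken up by the sieves) should give the O-aryl oxocarbenium ion 17 paired with the chiral phosphoramide anion; C-3 of the (Z)-enol gallate, whose C-4 terminus is conjugated to the 1,3,5-trioxygenated ring A, then attacks C-2 (Prins closure of the pyran ring), the ring-A-stabilised C-4 cation is held by the galloyl carbonyl as the cis-fused dioxolan-2-ylium ion 18, and C-8 of 4 opens 18 at C-4 in a Friedel–Crafts step that returns the proton. The closest known reaction types are the chiral-Brønsted-acid-catalysed asymmetric Prins cyclisation of homoallylic alcohols with aldehydes (an ortho-hydroxystyrene is the benzo analogue of a homoallylic alcohol), Prins/Friedel–Crafts cascades, and the Lewis-acid coupling of 3-O-acyl-4-alkoxyflavans with flavan nucleophiles. The pyran ring closes 6-endo-trig at the alkene onto the endocyclic oxocarbenium carbon, and the transient dioxolanylium ring closes 5-exo-trig onto C-4 and is opened again in the same flask. C-2 and C-3 are set cis by the Z geometry of the enol ester in a half-chair transition state with ring B equatorial on the E-oxocarbenium and the acyloxy group axial, their absolute sense is set by the chiral counter-anion, and C-4 is set trans to O-3 because the arene must enter anti to the participating ester. The step needs attack through C-3 and not C-4 of the alkene, which the acyl group secures by damping oxygen donation so that only the ring-A benzylic cation is stabilised, and it needs ring closure to outrun intermolecular arylation of the acetal-derived cations by 4, which the six-membered intramolecular closure and high dilution should secure.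

Step 13
Reactants: 19 protected dimer (2 equiv, excess recovered); 6 upper unit electrophile
Product: 20 benzyl-protected epicatechin gallate-(4β→8)-epicatechin gallate-(4β→8)-epicatechin gallate (henicosa-O-benzyl procyanidin C1 3,3′,3″-tri-O-gallate)
Conditions: TMSOTf (0.2 equiv), CH2Cl2, −78 °C; then Et3N
Reagents that add atoms: none
Why: Lewis-acid ionisation of the 4-alkoxy group with galloyl participation and Friedel–Crafts attack by C-8 of the central unit (the most reactive free ring-A position, between O-1 and the 7-benzyloxy group) anti to the participating ester, which sets the upper C-4 centre 4β.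

Step 14
Reactants: 20 protected trimer
Product: 21 procyanidin C1 3,3′,3″-tri-O-gallate
Conditions: H2 (1 atm), Pd(OH)2/C, THF/MeOH/H2O (20:1:1), rt
Reagents that add atoms: none
Why: Hydrogenolysis of the 21 benzyl ethers under neutral conditions, which leave the galloyl esters, the interflavan bonds and all stereocenters intact.

**Compound list**

1 | (−)-epicatechin, (2R,3R) | O[C@@H]1Cc2c(O)cc(O)cc2O[C@@H]1c1ccc(O)c(O)c1 | starting material
2 | 5,7,3′,4′-tetra-O-benzyl-(−)-epicatechin, (2R,3R) | O[C@@H]1Cc2c(OCc3ccccc3)cc(OCc3ccccc3)cc2O[C@@H]1c1ccc(OCc2ccccc2)c(OCc2ccccc2)c1 | intermediate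
3 | 3,4,5-tris(benzyloxy)benzoic acid | OC(=O)c1cc(OCc2ccccc2)c(OCc2ccccc2)c(OCc2ccccc2)c1 | starting material
4 | 5,7,3′,4′-tetra-O-benzyl-(−)-epicatechin 3-O-[3,4,5-tris(benzyloxy)benzoate], (2R,3R), lower unit | O=C(O[C@@H]1Cc2c(OCc3ccccc3)cc(OCc3ccccc3)cc2O[C@@H]1c1ccc(OCc2ccccc2)c(OCc2ccccc2)c1)c1cc(OCc2ccccc2)c(OCc2ccccc2)c(OCc2ccccc2)c1 | intermediate
5 | 4β-(2-ethoxyethoxy)-5,7,3′,4′-tetra-O-benzyl-(−)-epicatechin (epicatechin configuration at C-2 and C-3, 4-alkoxy trans to the 3-hydroxyl) | O[C@@H]1[C@@H](OCCOCC)c2c(OCc3ccccc3)cc(OCc3ccccc3)cc2O[C@@H]1c1ccc(OCc2ccccc2)c(OCc2ccccc2)c1 | intermediate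
6 | 4β-(2-ethoxyethoxy)-5,7,3′,4′-tetra-O-benzyl-(−)-epicatechin 3-O-[3,4,5-tris(benzyloxy)benzoate], upper unit | O=C(O[C@@H]1[C@@H](OCCOCC)c2c(OCc3ccccc3)cc(OCc3ccccc3)cc2O[C@@H]1c1ccc(OCc2ccccc2)c(OCc2ccccc2)c1)c1cc(OCc2ccccc2)c(OCc2ccccc2)c(OCc2ccccc2)c1 | intermediate
7 | 2,4,6-trihydroxybenzaldehyde | O=Cc1c(O)cc(O)cc1O | starting material
8 | 4,6-bis(benzyloxy)-2-hydroxybenzaldehyde | O=Cc1c(O)cc(OCc2ccccc2)cc1OCc1ccccc1 | intermediate
9 | 4,6-bis(benzyloxy)-2-(triisopropylsilyloxy)benzaldehyde | O=Cc1c(O[Si](C(C)C)(C(C)C)C(C)C)cc(OCc2ccccc2)cc1OCc1ccccc1 | intermediate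
10 | [3,5-bis(benzyloxy)-2-ethynylphenoxy]triisopropylsilane | C#Cc1c(O[Si](C(C)C)(C(C)C)C(C)C)cc(OCc2ccccc2)cc1OCc1ccccc1 | intermediate
11 | (Z)-2-[2,4-bis(benzyloxy)-6-(triisopropylsilyloxy)phenyl]ethenyl 3,4,5-tris(benzyloxy)benzoate | O=C(O/C=C\c1c(O[Si](C(C)C)(C(C)C)C(C)C)cc(OCc2ccccc2)cc1OCc1ccccc1)c1cc(OCc2ccccc2)c(OCc2ccccc2)c(OCc2ccccc2)c1 | intermediate
12 | (Z)-2-[2,4-bis(benzyloxy)-6-hydroxyphenyl]ethenyl 3,4,5-tris(benzyloxy)benzoate | O=C(O/C=C\c1c(O)cc(OCc2ccccc2)cc1OCc1ccccc1)c1cc(OCc2ccccc2)c(OCc2ccccc2)c(OCc2ccccc2)c1 | intermediate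
13 | 3,4-bis(benzyloxy)benzaldehyde | O=Cc1ccc(OCc2ccccc2)c(OCc2ccccc2)c1 | starting material
14 | 3,4-bis(benzyloxy)benzaldehyde dimethyl acetal | COC(OC)c1ccc(OCc2ccccc2)c(OCc2ccccc2)c1 | intermediate
15 | α-chloro ether, 1,2-bis(benzyloxy)-4-[chloro(methoxy)methyl]benzene (not isolated) | COC(Cl)c1ccc(OCc2ccccc2)c(OCc2ccccc2)c1 | intermediate
16 | (Z)-2-{2,4-bis(benzyloxy)-6-[(3,4-bis(benzyloxy)phenyl)(methoxy)methoxy]phenyl}ethenyl 3,4,5-tris(benzyloxy)benzoate (racemic at the acetal carbon) | COC(Oc1cc(OCc2ccccc2)cc(OCc2ccccc2)c1/C=C\OC(=O)c1cc(OCc2ccccc2)c(OCc2ccccc2)c(OCc2ccccc2)c1)c1ccc(OCc2ccccc2)c(OCc2ccccc2)c1 | intermediate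
17 | O-aryl oxocarbenium ion from 16 by loss of methoxide, Z enol gallate intact (not isolated) | O=C(O/C=C\c1c([O+]=Cc2ccc(OCc3ccccc3)c(OCc3ccccc3)c2)cc(OCc2ccccc2)cc1OCc1ccccc1)c1cc(OCc2ccccc2)c(OCc2ccccc2)c(OCc2ccccc2)c1 | intermediate
18 | cis-fused 2-[3,4,5-tris(benzyloxy)phenyl]-1,3-dioxolan-2-ylium ion bridging O-3 and C-4 of the new (2R,3S)-5,7,3′,4′-tetra-O-benzylflavan; ring B, O-3 and O-4 on the same face (not isolated) | c1ccccc1COc1cc(OCc2ccccc2)c2c(c1)O[C@H](c1ccc(OCc3ccccc3)c(OCc3ccccc3)c1)[C@@H]1OC(c3cc(OCc4ccccc4)c(OCc4ccccc4)c(OCc4ccccc4)c3)=[O+][C@H]21 | intermediate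
19 | tetradeca-O-benzyl procyanidin B2 3,3′-di-O-gallate: protected epicatechin gallate-(4β→8)-epicatechin gallate, both units 2,3-cis, central unit 3,4-trans | O=C(O[C@@H]1[C@@H](c2c(OCc4ccccc4)cc(OCc4ccccc4)c3c2O[C@H](c2ccc(OCc4ccccc4)c(OCc4ccccc4)c2)[C@H](OC(=O)c2cc(OCc4ccccc4)c(OCc4ccccc4)c(OCc4ccccc4)c2)C3)c2c(OCc3ccccc3)cc(OCc3ccccc3)cc2O[C@@H]1c1ccc(OCc2ccccc2)c(OCc2ccccc2)c1)c1cc(OCc2ccccc2)c(OCc2ccccc2)c(OCc2ccccc2)c1 | intermediate
20 | henicosa-O-benzyl procyanidin C1 3,3′,3″-tri-O-gallate: protected epicatechin gallate-(4β→8)-epicatechin gallate-(4β→8)-epicatechin gallate | O=C(O[C@@H]1[C@@H](c2c(OCc4ccccc4)cc(OCc4ccccc4)c3c2O[C@H](c2ccc(OCc4ccccc4)c(OCc4ccccc4)c2)[C@H](OC(=O)c2cc(OCc4ccccc4)c(OCc4ccccc4)c(OCc4ccccc4)c2)C3)c2c(OCc3ccccc3)cc(OCc3ccccc3)c([C@H]3c4c(OCc5ccccc5)cc(OCc5ccccc5)cc4O[C@H](c4ccc(OCc5ccccc5)c(OCc5ccccc5)c4)[C@@H]3OC(=O)c3cc(OCc4ccccc4)c(OCc4ccccc4)c(OCc4ccccc4)c3)c2O[C@@H]1c1ccc(OCc2ccccc2)c(OCc2ccccc2)c1)c1cc(OCc2ccccc2)c(OCc2ccccc2)c(OCc2ccccc2)c1 | intermediate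
21 | procyanidin C1 3,3′,3″-tri-O-gallate | O=C(O[C@@H]1[C@@H](c2c(O)cc(O)c3c2O[C@H](c2ccc(O)c(O)c2)[C@H](OC(=O)c2cc(O)c(O)c(O)c2)C3)c2c(O)cc(O)c([C@H]3c4c(O)cc(O)cc4O[C@H](c4ccc(O)c(O)c4)[C@@H]3OC(=O)c3cc(O)c(O)c(O)c3)c2O[C@@H]1c1ccc(O)c(O)c1)c1cc(O)c(O)c(O)c1 | target

**Step count and risks**

Total step count: 14. Longest linear sequence: 9 steps (steps 5, 6, 7, 8, 9, 11, 12, 13, 14).

Steps most likely to fail:

1. Step 12 (proposed new method). What may go wrong:
   - ionisation of the acetal on the phenol side, followed by intermolecular arylation of the released methoxycarbenium by the lower unit;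
   - protonation of the electron-rich styrene instead of the acetal;
   - weak facial discrimination in the chiral ion pair, so that the enantiomeric ring forms and appears as a diastereomeric dimer after coupling;
   - self-condensation through the free C-8 of the newly formed ring;
   - loss of the C-3 proton from the C-4 cation.

   Fallback with known chemistry: it sets out from 6 and 4 and comes back to the route at 19. Compound 6 has the constitution and configuration of the activated central unit, so the central pyran ring is taken from (−)-epicatechin instead of being closed. Compound 6 is condensed with an excess of 4 (TMSOTf, CH2Cl2, −78 °C), the galloyl group directing the 4β→8 bond as in step 13. This fallback makes no new compound (F0).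

2. Step 11. What may go wrong: premature ionisation of the α-chloro ether or of the mixed acetal, leading to uncatalysed ring closure or C-alkylation of ring A, and hydrolysis of the acetal during purification.

   Fallback: it sets out from 12 and 13 and comes back to the route at 19. No acetal is isolated; phenol 12, aldehyde 13 and an excess of 4 are condensed directly under the acid of step 12 with 5 Å sieves (three-component Prins-type condensation through the hemiacetal), so that 17 and 18 form as before. This fallback makes no new compound (F0).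

3. Step 8. What may go wrong: slow turnover at the doubly ortho-substituted alkyne, Markovnikov addition of the acid, or Z to E isomerisation of the enol ester.

   Fallback: it sets out from 10 and comes back to the route at 11. Trans-hydroboration of 10 (pinacolborane, [RhCl(C8H12)]2, P(iPr)3, Et3N, cyclohexane, rt) should give (Z)-2-{2-[2,4-bis(benzyloxy)-6-(triisopropylsilyloxy)phenyl]ethenyl}-4,4,5,5-tetramethyl-1,3,2-dioxaborolane F1. Chan–Lam-type C–O coupling of this boronate with acid 3 (Cu(OAc)2, Et3N, 4 Å sieves, air, CH2Cl2) should proceed with retention of the alkene geometry to 11.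

Further compounds
F0 | step 12 | none | none
F0 | step 11 | none | none
F1 | step 8 | (Z)-2-{2-[2,4-bis(benzyloxy)-6-(triisopropylsilyloxy)phenyl]ethenyl}-4,4,5,5-tetramethyl-1,3,2-dioxaborolane | CC1(C)OB(/C=C\c2c(O[Si](C(C)C)(C(C)C)C(C)C)cc(OCc3ccccc3)cc2OCc2ccccc2)OC1(C)C
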